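## Retrosynthetic overview

1. Cedrane numbering is used. Ring C = C1–C2–C3–C4–C5 (C2 carries the formyl carbon C12). Ring B = C1–C5–C6–C7–C11 (C6 carries C13H2OH endo and C14H3 exo; C11 is the one-carbon bridge). Ring A = C1–C7–C8=C9–C10–C11 (C8 carries C15O2H, C10 the acyloxy group). Last disconnections: the O10 ester (Yamaguchi, acid 32), the C12 aldehyde (from a TES-protected alcohol), and acid-labile protection of the C13 and chain hydroxyls and of the C15 acid.
2. The C10 alcohol comes from enone 24 (Luche reduction), and 24 from allylic oxidation of 23. The C11 methylene comes from the C11 ketone of 19 (tosylhydrazone reduction). Keto enal 17 comes from the strained photoadducts 13/14 by push–pull cyclopropane cleavage, which creates ring A and turns the aryl ether oxygen into O12.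
3. Key disconnection: C1–C5 and C6–C7, formed together by an intramolecular arene–alkene meta photocycloaddition of dihydrobenzofuran 12. The enabling feature: ring B is a two-carbon unit (C5–C6) bonded to C1 and C7, the 1,3-related carbons of six-membered ring A that flank the bridge carbon C11, so ring A is a latent benzene ring (C15 on C8, para to the chain on C1). C2–C3–C4 is the three-carbon tether from C1 to C5. C12 on C2 is cis to C11 across ring C, so its oxygen can be the aryl ether (donor) oxygen on C11 in a five-membered ring.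
4. 12 comes from (S)-3-vinyl-dihydrobenzofuran 6 and vinyl iodide 10 (hydroboration/Suzuki–Miyaura), 6 from (S)-alcohol 5 (Mitsunobu), and 5 from arylboronate 3 and cis-butenediol 4 by rhodium-catalysed asymmetric arylation. This is the only stereocentre set by a catalyst; the other five are relayed from it.
5. Ring order: dihydrofuran ring (step 4, temporary) → rings C and B plus a cyclopropane (step 8) → ring A by cyclopropane cleavage with opening of the dihydrofuran ring (step 9).

Key step: step 8

Remark on the chemistry (assumptions): hydroxy ketones 17–19 are drawn open; reversible closure of O12 onto C11 to a strained bridged hemiketal would not change any step. The cyclopropane regioisomers 13 and 14 are carried on together. In step 3 the enantiomer of the diene ligand that delivers the 2S alcohol is used. For all tricyclic compounds the SMILES defines the configuration; C1, C2, C5, C6, C7 are as in the target.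

## Route

Step 1
Reactants: 1 4-bromo-3-hydroxybenzaldehyde
Product: 2 2-bromo-5-(dimethoxymethyl)phenol
Conditions: HC(OMe)3, MeOH, TsOH·H2O (cat.), 23 °C; Et3N quench
Reagents that add atoms: trimethyl orthoformate, COC(OC)OC; methanol, CO
Why: Acid-catalysed acetalisation with the orthoformate as water scavenger masks the formyl group as a non-conjugated acetal, which keeps a carbonyl chromophore off the arene and survives all basic and organometallic steps up to the photoreaction.

Step 2
Reactants: 2 2-bromo-5-(dimethoxymethyl)phenol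
Product: 3 5-(dimethoxymethyl)-2-(4,4,5,5-tetramethyl-1,3,2-dioxaborolan-2-yl)phenol
Conditions: B2pin2, Pd(dppf)Cl2 (cat.), KOAc, 1,4-dioxane, 85 °C
Reagents that add atoms: bis(pinacolato)diboron, CC1(C)OB(OC1(C)C)B1OC(C)(C)C(C)(C)O1
Why: Miyaura borylation of the aryl bromide, whose weak acetate base should tolerate the free phenol and the acetal.

Step 3
Reactants: 3 5-(dimethoxymethyl)-2-(4,4,5,5-tetramethyl-1,3,2-dioxaborolan-2-yl)phenol; 4 (Z)-but-2-ene-1,4-diol
Product: 5 (2S)-2-[4-(dimethoxymethyl)-2-hydroxyphenyl]but-3-en-1-ol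
Conditions: [RhCl(C2H4)2]2 (cat.), chiral bicyclo[2.2.2]octadiene ligand Bn-bod* (cat.), KOH (0.2 equiv), dioxane/H2O, 50 °C
Reagents that add atoms: none
Why: Rhodium-catalysed substitutive arylation of a cis-allylic diol (arylrhodation of the symmetric alkene, then β-hydroxide elimination) should give the branched alcohol, with the chiral diene selecting the alkene face in the arylrhodation and so setting the 2S centre, the only catalyst-controlled stereocentre of the route.

Step 4
Reactants: 5 (2S)-2-[4-(dimethoxymethyl)-2-hydroxyphenyl]but-3-en-1-ol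
Product: 6 (3S)-6-(dimethoxymethyl)-3-ethenyl-2,3-dihydro-1-benzofuran
Conditions: PPh3, DIAD, THF, 0 to 23 °C
Reagents that add atoms: none
Why: Intramolecular Mitsunobu etherification (5-exo-tet attack of the phenoxide on the activated primary carbon) should close the dihydrofuran ring without touching the adjacent stereocentre.

Step 5
Reactants: 7 prop-2-yn-1-ol
Product: 9 (2E)-3-iodo-2-methylprop-2-en-1-ol, via alkenylalane 8 (not isolated)
Conditions: AlMe3 (3 equiv), Cp2ZrCl2 (0.25 equiv), CH2Cl2, 0 to 23 °C; then I2, THF, −30 °C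
Reagents that add atoms: trimethylaluminium, C[Al](C)C; iodine, II
Why: Zirconium-catalysed carboalumination (Negishi) adds CH3 and aluminium syn across the alkyne with aluminium at the terminus, and iodinolysis with retention should give the E iodide.

Step 6
Reactants: 9 (2E)-3-iodo-2-methylprop-2-en-1-ol
Product: 10 tert-butyl{[(2E)-3-iodo-2-methylprop-2-en-1-yl]oxy}dimethylsilane
Conditions: TBSCl, imidazole, CH2Cl2, 23 °C
Reagents that add atoms: tert-butyldimethylsilyl chloride, CC(C)(C)[Si](C)(C)Cl
Why: Standard silylation of the primary allylic alcohol gives an ether without an aryl chromophore that should survive the photoreaction and all steps up to the final acidolysis.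

Step 7
Reactants: 6 (3S)-6-(dimethoxymethyl)-3-ethenyl-2,3-dihydro-1-benzofuran; 10 tert-butyl{[(2E)-3-iodo-2-methylprop-2-en-1-yl]oxy}dimethylsilane
Product: 12 tert-butyl({(2E)-5-[(3S)-6-(dimethoxymethyl)-2,3-dihydro-1-benzofuran-3-yl]-2-methylpent-2-en-1-yl}oxy)dimethylsilane, via alkylborane 11 (not isolated)
Conditions: 9-BBN, THF, 0 to 23 °C; then 10, Pd(dppf)Cl2 (cat.), AsPh3, Cs2CO3, DMF/H2O, 23 °C
Reagents that add atoms: none
Why: Anti-Markovnikov hydroboration of the vinyl group followed by B-alkyl Suzuki–Miyaura coupling should join the fragments with retention of the E alkene geometry and leave the stereocentre and the acetal untouched.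

Step 8
Reactants: 12 tert-butyl({(2E)-5-[(3S)-6-(dimethoxymethyl)-2,3-dihydro-1-benzofuran-3-yl]-2-methylpent-2-en-1-yl}oxy)dimethylsilane
Product: 13 vinylcyclopropane photoadduct A (13-TBSO-15,15-dimethoxy-11,12-epoxy-8,11-cyclocedr-9-ene) plus 14 vinylcyclopropane photoadduct B (13-TBSO-15,15-dimethoxy-11,12-epoxy-10,11-cyclocedr-8-ene); regioisomers of cyclopropane closure, carried on together
Conditions: hν (254 nm, low-pressure Hg lamp, quartz), degassed cyclohexane (0.005 M), 23 °C
Reagents that add atoms: none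
Why: Excitation of the alkoxyarene gives an intramolecular exciplex with the tethered alkene, which bonds C5 to the ipso carbon C1 and C6 to C7, the two ring carbons flanking the oxygen-bearing C11 (meta addition), and the resulting bridged biradical or zwitterion closes from C11 to C8 or to C10 to give 13 and 14. The closest known reaction type is the ortho-alkoxy-directed intramolecular arene–alkene meta photocycloaddition of 5-arylpent-1-enes that carry a benzylic stereocentre and a trisubstituted alkene, which is used for cedrane-type skeletons. Ring C closes as a five-membered ring through the three-carbon tether (5-exo-type bonding of the alkene CH to the ipso carbon), ring B forms as a formal (3+2) union of the arene unit C1–C11–C7 with C5=C6, and the cyclopropane arises by 1,3-closure of the biradical. C1, C5, C7 and C11 should be set by the preset centre C2: its ring-locked C12 lies in the arene plane on the oxygen side, so the chain and the alkene can reach only one arene face; C6 follows from the E alkene geometry through suprafacial addition (CH2OTBS endo, CH3 exo). The step needs 1,3-addition across C11 and not across the unsubstituted ortho carbon or an ortho (2+2) addition, which the ring-oxygen donor on C11 and the σ-acceptor acetal at the end of the developing allyl unit should secure; the direction of cyclopropane closure is left free because 13 and 14 converge in step 9.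

Step 9
Reactants: 13 vinylcyclopropane photoadduct A; 14 vinylcyclopropane photoadduct B
Product: 17 13-[(tert-butyldimethylsilyl)oxy]-12-hydroxy-11-oxocedr-8-en-15-al, via cyclopropyl aldehyde 15 (not isolated), via cyclopropyl enal 16 (not isolated)
Conditions: PPTS (cat.), acetone/H2O (10:1), 45 °C
Reagents that add atoms: water, O
Why: Acetal hydrolysis turns both isomers into donor–acceptor cyclopropanes (ether oxygen on C11 as donor, formyl group on C8 as acceptor, directly in 15 and through C8=C9 in 16), and acid-promoted heterolysis of C8–C11 or C10–C11 (donor–acceptor cyclopropane ring-opening, as in the acid cleavage of 1-alkoxy meta photoadducts to bicyclo[3.2.1]octenones) should release the ring strain to one dienol/oxocarbenium ion that is hydrated at C11 and tautomerises to the conjugated enal, which forms ring A, frees O12 and erases the C8/C10 stereocentres of the adducts without creating a new one.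

Step 10
Reactants: 17 13-[(tert-butyldimethylsilyl)oxy]-12-hydroxy-11-oxocedr-8-en-15-al
Product: 18 13-[(tert-butyldimethylsilyl)oxy]-12-hydroxy-11-oxocedr-8-en-15-oic acid
Conditions: NaClO2, NaH2PO4, 2-methylbut-2-ene, t-BuOH/H2O, 0 to 23 °C
Reagents that add atoms: sodium chlorite, [Na+].[O-]Cl=O
Why: Pinnick oxidation should convert the enal into the acid without touching the ketone, the primary alcohol or the silyl ether.

Step 11
Reactants: 18 13-[(tert-butyldimethylsilyl)oxy]-12-hydroxy-11-oxocedr-8-en-15-oic acid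
Product: 19 tert-butyl 13-[(tert-butyldimethylsilyl)oxy]-12-hydroxy-11-oxocedr-8-en-15-oate
Conditions: Me2NCH(Ot-Bu)2, toluene, 80 °C
Reagents that add atoms: N,N-dimethylformamide di-tert-butyl acetal, CN(C)C(OC(C)(C)C)OC(C)(C)C
Why: Esterification with the amide acetal alkylates only the carboxylic acid and gives a tert-butyl ester that should withstand the later reduction and oxidation steps and fall to acid at the end.

Step 12
Reactants: 19 tert-butyl 13-[(tert-butyldimethylsilyl)oxy]-12-hydroxy-11-oxocedr-8-en-15-oate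
Product: 20 tert-butyl 13-[(tert-butyldimethylsilyl)oxy]-12-hydroxy-11-(tosylhydrazono)cedr-8-en-15-oate
Conditions: TsNHNH2, AcOH (cat.), 4 Å sieves, THF, 55 °C
Reagents that add atoms: 4-methylbenzenesulfonohydrazide, Cc1ccc(cc1)S(=O)(=O)NN
Why: Condensation of the strained, electrophilic bridging ketone with tosylhydrazide (hydrazone formation) should proceed although C11 lies between two bridgeheads, and for the same reason no elimination pathway is open to the hydrazone.

Step 13
Reactants: 20 tert-butyl 13-[(tert-butyldimethylsilyl)oxy]-12-hydroxy-11-(tosylhydrazono)cedr-8-en-15-oate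
Product: 22 tert-butyl 13-[(tert-butyldimethylsilyl)oxy]-12-hydroxycedr-8-en-15-oate, via boryl hydrazine 21 (not isolated)
Conditions: catecholborane (excess), CHCl3, 0 °C; then NaOAc·3H2O, reflux
Reagents that add atoms: none
Why: Tosylhydrazone reduction (hydride transfer from catecholborane to C=N, then acetate-induced loss of sulfinate and dinitrogen) should replace the C11 oxygen by hydrogen under conditions that spare the enoate, the silyl ether and the tert-butyl ester.

Step 14
Reactants: 22 tert-butyl 13-[(tert-butyldimethylsilyl)oxy]-12-hydroxycedr-8-en-15-oate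
Product: 23 tert-butyl 13-[(tert-butyldimethylsilyl)oxy]-12-[(triethylsilyl)oxy]cedr-8-en-15-oate
Conditions: TESCl, imidazole, CH2Cl2, 0 °C
Reagents that add atoms: chlorotriethylsilane, CC[Si](Cl)(CC)CC
Why: Silylation of the only free hydroxyl as a TES ether gives a group that can later be removed in the presence of the TBS ethers.

Step 15
Reactants: 23 tert-butyl 13-[(tert-butyldimethylsilyl)oxy]-12-[(triethylsilyl)oxy]cedr-8-en-15-oate
Product: 24 tert-butyl 13-[(tert-butyldimethylsilyl)oxy]-10-oxo-12-[(triethylsilyl)oxy]cedr-8-en-15-oate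
Conditions: Rh2(cap)4 (dirhodium tetracaprolactamate, cat.), t-BuOOH (70% aq.), ClCH2CH2Cl, 40 °C
Reagents that add atoms: tert-butyl hydroperoxide, CC(C)(C)OO
Why: Allylic C–H oxidation by tert-butylperoxyl radicals, known for cyclohex-1-ene carboxylates and enones, should convert the only reactive allylic position (C10H2; the other allylic carbon C7 is a bridgehead) into the ketone.

Step 16
Reactants: 24 tert-butyl 13-[(tert-butyldimethylsilyl)oxy]-10-oxo-12-[(triethylsilyl)oxy]cedr-8-en-15-oate
Product: 25 tert-butyl 13-[(tert-butyldimethylsilyl)oxy]-10-hydroxy-12-[(triethylsilyl)oxy]cedr-8-en-15-oate (10-OH on the side of the C5–C6 bridge)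
Conditions: NaBH4, CeCl3·7H2O, MeOH, −78 °C
Reagents that add atoms: none
Why: Luche 1,2-reduction should deliver hydride to the C10 carbonyl from the face syn to the one-carbon bridge (axial attack, away from the C5–C6 bridge with its endo CH2OTBS group), which places the hydroxyl on the side of the C5–C6 bridge as in the target.

Step 17
Reactants: 26 9-bromononanoic acid
Product: 27 (8-carboxyoctyl)triphenylphosphonium bromide
Conditions: PPh3, MeCN, reflux
Reagents that add atoms: triphenylphosphine, c1ccc(cc1)P(c1ccccc1)c1ccccc1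
Why: SN2 quaternisation of the phosphine by the primary bromide gives the Wittig salt.

Step 18
Reactants: 28 heptane-1,7-diol
Product: 29 7-[(tert-butyldimethylsilyl)oxy]heptan-1-ol
Conditions: NaH (1.0 equiv), THF, 0 °C; then TBSCl, 23 °C
Reagents that add atoms: tert-butyldimethylsilyl chloride, CC(C)(C)[Si](C)(C)Cl
Why: Monosilylation of the symmetric diol through its sparingly soluble monosodium alkoxide should favour the mono-ether.

Step 19
Reactants: 29 7-[(tert-butyldimethylsilyl)oxy]heptan-1-ol
Product: 30 7-[(tert-butyldimethylsilyl)oxy]heptanal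
Conditions: Dess–Martin periodinane, CH2Cl2, 0 to 23 °C
Reagents that add atoms: none
Why: Dess–Martin oxidation of the primary alcohol stops at the aldehyde.

Step 20
Reactants: 27 (8-carboxyoctyl)triphenylphosphonium bromide; 30 7-[(tert-butyldimethylsilyl)oxy]heptanal
Product: 32 (9Z)-16-[(tert-butyldimethylsilyl)oxy]hexadec-9-enoic acid, via ylide 31 (not isolated)
Conditions: NaN(SiMe3)2 (2.1 equiv), THF, −78 °C; then 30, −78 to 23 °C; aq. NH4Cl
Reagents that add atoms: none
Why: The Wittig reaction of a non-stabilised ylide under lithium-free conditions should give the Z alkene through kinetically controlled cis-oxaphosphetane formation.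

Step 21
Reactants: 25 tert-butyl 13-[(tert-butyldimethylsilyl)oxy]-10-hydroxy-12-[(triethylsilyl)oxy]cedr-8-en-15-oate; 32 (9Z)-16-[(tert-butyldimethylsilyl)oxy]hexadec-9-enoic acid
Product: 34 tert-butyl 10-{[(9Z)-16-(tert-butyldimethylsilyloxy)hexadec-9-enoyl]oxy}-13-[(tert-butyldimethylsilyl)oxy]-12-[(triethylsilyl)oxy]cedr-8-en-15-oate, via mixed anhydride 33 (not isolated)
Conditions: 2,4,6-Cl3C6H2COCl, Et3N, THF, 23 °C; then 25, DMAP, toluene, 40 °C
Reagents that add atoms: none
Why: Yamaguchi esterification should acylate the hindered secondary allylic alcohol through the acyl-DMAP species with retention at C10.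

Step 22
Reactants: 34 the fully protected ester
Product: 35 tert-butyl 10-{[(9Z)-16-(tert-butyldimethylsilyloxy)hexadec-9-enoyl]oxy}-13-[(tert-butyldimethylsilyl)oxy]-12-hydroxycedr-8-en-15-oate
Conditions: PPTS (cat.), MeOH/CH2Cl2, 0 °C
Reagents that add atoms: none
Why: Mild acid methanolysis should remove the primary TES ether much faster than the primary and the neopentyl TBS ethers.

Step 23
Reactants: 35 the C12 alcohol
Product: 36 tert-butyl 10-{[(9Z)-16-(tert-butyldimethylsilyloxy)hexadec-9-enoyl]oxy}-13-[(tert-butyldimethylsilyl)oxy]-12-oxocedr-8-en-15-oate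
Conditions: Dess–Martin periodinane, CH2Cl2, 0 °C
Reagents that add atoms: none
Why: Dess–Martin oxidation gives the aldehyde under non-basic conditions, so the epimerisable C2 centre should be kept.

Step 24
Reactants: 36 the protected aldehyde
Product: 37 target, 10-{[(9Z)-16-hydroxyhexadec-9-enoyl]oxy}-13-hydroxy-12-oxocedr-8-en-15-oic acid
Conditions: TFA/CH2Cl2/H2O (10:30:1), 0 to 23 °C; toluene azeotrope
Reagents that add atoms: none
Why: Acidolysis should cleave the tert-butyl ester (loss of isobutene) and both TBS ethers in one operation, under conditions that neither enolise the C2 aldehyde nor ionise the electron-poor allylic ester.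

## Compound list

1 | 4-bromo-3-hydroxybenzaldehyde | O=Cc1ccc(Br)c(O)c1 | starting material
2 | 2-bromo-5-(dimethoxymethyl)phenol | COC(OC)c1ccc(Br)c(O)c1 | intermediate
3 | 5-(dimethoxymethyl)-2-(4,4,5,5-tetramethyl-1,3,2-dioxaborolan-2-yl)phenol | COC(OC)c1ccc(B2OC(C)(C)C(C)(C)O2)c(O)c1 | intermediate
4 | (Z)-but-2-ene-1,4-diol | OC/C=C\CO | starting material
5 | (2S)-2-[4-(dimethoxymethyl)-2-hydroxyphenyl]but-3-en-1-ol | COC(OC)c1ccc(c(O)c1)[C@@H](CO)C=C | intermediate
6 | (3S)-6-(dimethoxymethyl)-3-ethenyl-2,3-dihydro-1-benzofuran | COC(OC)c1ccc2c(c1)OC[C@H]2C=C | intermediate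
7 | prop-2-yn-1-ol | C#CCO | starting material
8 | (E)-alkenylalane, Me2Al–CH=C(CH3)–CH2O–AlMe2 | C[Al](C)/C=C(\C)CO[Al](C)C | intermediate (not isolated)
9 | (2E)-3-iodo-2-methylprop-2-en-1-ol | I/C=C(\C)CO | intermediate
10 | tert-butyl{[(2E)-3-iodo-2-methylprop-2-en-1-yl]oxy}dimethylsilane | I/C=C(\C)CO[Si](C)(C)C(C)(C)C | intermediate
11 | 9-{2-[(3S)-6-(dimethoxymethyl)-2,3-dihydro-1-benzofuran-3-yl]ethyl}-9-borabicyclo[3.3.1]nonane | COC(OC)c1ccc2c(c1)OC[C@H]2CCB1C2CCCC1CCC2 | intermediate (not isolated)
12 | tert-butyl({(2E)-5-[(3S)-6-(dimethoxymethyl)-2,3-dihydro-1-benzofuran-3-yl]-2-methylpent-2-en-1-yl}oxy)dimethylsilane | COC(OC)c1ccc2c(c1)OC[C@H]2CC/C=C(\C)CO[Si](C)(C)C(C)(C)C | intermediate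
13 | photoadduct A: 13-TBSO-15,15-dimethoxy-11,12-epoxy-8,11-cyclocedr-9-ene (cyclopropane C7–C8–C11; H7, O11 and the acetal cis on it) | C[C@@]1(CO[Si](C)(C)C(C)(C)C)[C@H]2[C@@]4(O5)[C@@]3(C=C[C@@]24C(OC)OC)[C@@H](C5)CC[C@@H]13 | intermediate
14 | photoadduct B: 13-TBSO-15,15-dimethoxy-11,12-epoxy-10,11-cyclocedr-8-ene (cyclopropane C1–C10–C11) | C[C@@]1(CO[Si](C)(C)C(C)(C)C)[C@H]2[C@@]4(O5)[C@@]3([C@H]4C=C2C(OC)OC)[C@@H](C5)CC[C@@H]13 | intermediate
15 | 13-TBSO-11,12-epoxy-8,11-cyclocedr-9-en-15-al | C[C@@]1(CO[Si](C)(C)C(C)(C)C)[C@H]2[C@@]4(O5)[C@@]3(C=C[C@@]24C=O)[C@@H](C5)CC[C@@H]13 | intermediate (not isolated)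
16 | 13-TBSO-11,12-epoxy-10,11-cyclocedr-8-en-15-al | C[C@@]1(CO[Si](C)(C)C(C)(C)C)[C@H]2[C@@]4(O5)[C@@]3([C@H]4C=C2C=O)[C@@H](C5)CC[C@@H]13 | intermediate (not isolated)
17 | 13-[(tert-butyldimethylsilyl)oxy]-12-hydroxy-11-oxocedr-8-en-15-al | C[C@@]1(CO[Si](C)(C)C(C)(C)C)[C@H]2C(=O)[C@@]3(CC=C2C=O)[C@@H](CO)CC[C@@H]13 | intermediate
18 | 13-[(tert-butyldimethylsilyl)oxy]-12-hydroxy-11-oxocedr-8-en-15-oic acid | C[C@@]1(CO[Si](C)(C)C(C)(C)C)[C@H]2C(=O)[C@@]3(CC=C2C(=O)O)[C@@H](CO)CC[C@@H]13 | intermediate
19 | tert-butyl 13-[(tert-butyldimethylsilyl)oxy]-12-hydroxy-11-oxocedr-8-en-15-oate | C[C@@]1(CO[Si](C)(C)C(C)(C)C)[C@H]2C(=O)[C@@]3(CC=C2C(=O)OC(C)(C)C)[C@@H](CO)CC[C@@H]13 | intermediate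
20 | 11-tosylhydrazone of 19 (C=N geometry not defined) | C[C@@]1(CO[Si](C)(C)C(C)(C)C)[C@H]2C(=NNS(=O)(=O)c4ccc(C)cc4)[C@@]3(CC=C2C(=O)OC(C)(C)C)[C@@H](CO)CC[C@@H]13 | intermediate
21 | N-(1,3,2-benzodioxaborol-2-yl)-N′-tosylhydrazine at C11 (C11 configuration not defined, transient) | C[C@@]1(CO[Si](C)(C)C(C)(C)C)[C@H]2C(N(NS(=O)(=O)c4ccc(C)cc4)B4Oc5ccccc5O4)[C@@]3(CC=C2C(=O)OC(C)(C)C)[C@@H](CO)CC[C@@H]13 | intermediate (not isolated)
22 | tert-butyl 13-[(tert-butyldimethylsilyl)oxy]-12-hydroxycedr-8-en-15-oate | C[C@@]1(CO[Si](C)(C)C(C)(C)C)[C@H]2C[C@@]3(CC=C2C(=O)OC(C)(C)C)[C@@H](CO)CC[C@@H]13 | intermediate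
23 | tert-butyl 13-[(tert-butyldimethylsilyl)oxy]-12-[(triethylsilyl)oxy]cedr-8-en-15-oate | C[C@@]1(CO[Si](C)(C)C(C)(C)C)[C@H]2C[C@@]3(CC=C2C(=O)OC(C)(C)C)[C@@H](CO[Si](CC)(CC)CC)CC[C@@H]13 | intermediate
24 | tert-butyl 13-[(tert-butyldimethylsilyl)oxy]-10-oxo-12-[(triethylsilyl)oxy]cedr-8-en-15-oate | C[C@@]1(CO[Si](C)(C)C(C)(C)C)[C@H]2C[C@@]3(C(=O)C=C2C(=O)OC(C)(C)C)[C@@H](CO[Si](CC)(CC)CC)CC[C@@H]13 | intermediate
25 | tert-butyl 13-[(tert-butyldimethylsilyl)oxy]-10-hydroxy-12-[(triethylsilyl)oxy]cedr-8-en-15-oate (10-OH as in the target) | C[C@@]1(CO[Si](C)(C)C(C)(C)C)[C@H]2C[C@@]3([C@@H](O)C=C2C(=O)OC(C)(C)C)[C@@H](CO[Si](CC)(CC)CC)CC[C@@H]13 | intermediate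
26 | 9-bromononanoic acid | OC(=O)CCCCCCCCBr | starting material
27 | (8-carboxyoctyl)triphenylphosphonium bromide | OC(=O)CCCCCCCC[P+](c1ccccc1)(c1ccccc1)c1ccccc1.[Br-] | intermediate
28 | heptane-1,7-diol | OCCCCCCCO | starting material
29 | 7-[(tert-butyldimethylsilyl)oxy]heptan-1-ol | OCCCCCCCO[Si](C)(C)C(C)(C)C | intermediate
30 | 7-[(tert-butyldimethylsilyl)oxy]heptanal | O=CCCCCCCO[Si](C)(C)C(C)(C)C | intermediate
31 | sodium 9-(triphenylphosphoranylidene)nonanoate | [Na+].[O-]C(=O)CCCCCCCC=P(c1ccccc1)(c1ccccc1)c1ccccc1 | intermediate (not isolated)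
32 | (9Z)-16-[(tert-butyldimethylsilyl)oxy]hexadec-9-enoic acid | OC(=O)CCCCCCC/C=C\CCCCCCO[Si](C)(C)C(C)(C)C | intermediate
33 | mixed anhydride of 32 with 2,4,6-trichlorobenzoic acid | Clc1cc(Cl)c(C(=O)OC(=O)CCCCCCC/C=C\CCCCCCO[Si](C)(C)C(C)(C)C)c(Cl)c1 | intermediate (not isolated)
34 | tert-butyl 10-{[(9Z)-16-(tert-butyldimethylsilyloxy)hexadec-9-enoyl]oxy}-13-[(tert-butyldimethylsilyl)oxy]-12-[(triethylsilyl)oxy]cedr-8-en-15-oate | C[C@@]1(CO[Si](C)(C)C(C)(C)C)[C@H]2C[C@@]3([C@@H](OC(=O)CCCCCCC/C=C\CCCCCCO[Si](C)(C)C(C)(C)C)C=C2C(=O)OC(C)(C)C)[C@@H](CO[Si](CC)(CC)CC)CC[C@@H]13 | intermediate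
35 | 12-alcohol (34 without the TES group) | C[C@@]1(CO[Si](C)(C)C(C)(C)C)[C@H]2C[C@@]3([C@@H](OC(=O)CCCCCCC/C=C\CCCCCCO[Si](C)(C)C(C)(C)C)C=C2C(=O)OC(C)(C)C)[C@@H](CO)CC[C@@H]13 | intermediate
36 | 12-aldehyde, tert-butyl ester, bis-TBS ether | C[C@@]1(CO[Si](C)(C)C(C)(C)C)[C@H]2C[C@@]3([C@@H](OC(=O)CCCCCCC/C=C\CCCCCCO[Si](C)(C)C(C)(C)C)C=C2C(=O)OC(C)(C)C)[C@@H](C=O)CC[C@@H]13 | intermediate
37 | 10-{[(9Z)-16-hydroxyhexadec-9-enoyl]oxy}-13-hydroxy-12-oxocedr-8-en-15-oic acid | C[C@@]1(CO)[C@H]2C[C@@]3([C@@H](OC(=O)CCCCCCC/C=C\CCCCCCO)C=C2C(=O)O)[C@@H](C=O)CC[C@@H]13 | target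

## Step count and risks

Total steps: 24. Longest linear sequence: 18 (steps 1–4, 7–16, 21–24).

Most likely to fail:

1. Step 8. The five-membered ether ring fixes the first bond of the chain at a set angle to the arene. If the alkene then reaches the two reacting carbons poorly, three processes would compete: E/Z isomerisation of the alkene in the exciplex (loss of the C6 configuration), ortho (2+2) addition, or 1,3-addition across the unsubstituted ortho carbon. Fallback: replace the dihydrofuran ring by a seven-membered cyclic formal, which still holds C12 on the oxygen side of the arene but leaves the chain free. The fallback sets out from 5. CH2Br2/NaH in DMF should give (5S)-8-(dimethoxymethyl)-5-ethenyl-4,5-dihydro-1,3-benzodioxepine F1. Hydroboration and Suzuki–Miyaura coupling with 10 as in step 7 should give the photosubstrate (5S)-5-[(3E)-5-(tert-butyldimethylsilyloxy)-4-methylpent-3-enyl]-8-(dimethoxymethyl)-4,5-dihydro-1,3-benzodioxepine F2. Irradiation as in step 8 (aryloxymethyl ethers are established donors for this photoreaction) should give the formal-bridged photoadduct with the C7–C8–C11 cyclopropane F3 and the formal-bridged photoadduct with the C1–C10–C11 cyclopropane F4. PPTS in aqueous acetone then hydrolyses the acetal, opens the cyclopropane and loses the O–CH2–O carbon as formaldehyde, so the fallback comes back to the route at 17.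

2. Step 9. Heterolysis may stall at the aldehydes 15 and 16, because the cation at C11 sits in a strained five-membered oxocarbenium ring and the vinylogous push–pull activation in 16 is weak. The dienol may also be protonated at C8 without the alkene moving into conjugation. Fallback: electrophile-driven opening followed by radical convergence. It sets out from the mixture 13/14. NBS in aqueous acetone (NaHCO3) should attack the alkene from the exposed face and open the cyclopropane to the 10-bromo-8-ene keto acetal F5 (from 13) and the 8-bromo-9-ene keto acetal F6 (from 14). Bu3SnH/AIBN should reduce both through the same allyl radical to the 8-ene keto acetal F7. Mild acid hydrolysis of this acetal gives 17, where the fallback comes back to the route.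

3. Step 15. Hydrogen abstraction by the peroxyl radical may occur at the O–CH2 groups of the silyl ethers, or be slow at the neopentyl, electron-poor allylic methylene, so that over-oxidation and silyl ether loss compete. Fallback: oxygenation of C10 through the extended enolate. It sets out from 23. LiN(i-Pr)2/HMPA and then Me3SiCl should give the silyl dienol ketene acetal F8 by γ-deprotonation at C10. mCPBA (vinylogous Rubottom oxidation) should give, after loss of the silyl group, the 10-epi alcohol F9, with oxygen delivered to the exposed face. Dess–Martin oxidation then gives enone 24, where the fallback comes back to the route; the Luche reduction of step 16 sets C10 as before.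

Further compounds
F1 | step 8 | (5S)-8-(dimethoxymethyl)-5-ethenyl-4,5-dihydro-1,3-benzodioxepine | COC(OC)c1ccc2c(c1)OCOC[C@H]2C=C
F2 | step 8 | (5S)-5-[(3E)-5-(tert-butyldimethylsilyloxy)-4-methylpent-3-enyl]-8-(dimethoxymethyl)-4,5-dihydro-1,3-benzodioxepine | COC(OC)c1ccc2c(c1)OCOC[C@H]2CC/C=C(\C)CO[Si](C)(C)C(C)(C)C
F3 | step 8 | formal-bridged photoadduct with the C7–C8–C11 cyclopropane (9-ene) | C[C@@]1(CO[Si](C)(C)C(C)(C)C)[C@H]2[C@@]4(OCO5)[C@@]3(C=C[C@@]24C(OC)OC)[C@@H](C5)CC[C@@H]13
F4 | step 8 | formal-bridged photoadduct with the C1–C10–C11 cyclopropane (8-ene) | C[C@@]1(CO[Si](C)(C)C(C)(C)C)[C@H]2[C@@]4(OCO5)[C@@]3([C@H]4C=C2C(OC)OC)[C@@H](C5)CC[C@@H]13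
F5 | step 9 | 10-bromo-13-TBSO-12-hydroxy-15,15-dimethoxycedr-8-en-11-one (bromine on the exposed face) | C[C@@]1(CO[Si](C)(C)C(C)(C)C)[C@H]2C(=O)[C@@]3([C@H](Br)C=C2C(OC)OC)[C@@H](CO)CC[C@@H]13
F6 | step 9 | 8-bromo-13-TBSO-12-hydroxy-15,15-dimethoxycedr-9-en-11-one (bromine on the exposed face) | C[C@@]1(CO[Si](C)(C)C(C)(C)C)[C@H]2C(=O)[C@@]3(C=C[C@@]2(Br)C(OC)OC)[C@@H](CO)CC[C@@H]13
F7 | step 9 | 13-TBSO-12-hydroxy-15,15-dimethoxycedr-8-en-11-one | C[C@@]1(CO[Si](C)(C)C(C)(C)C)[C@H]2C(=O)[C@@]3(CC=C2C(OC)OC)[C@@H](CO)CC[C@@H]13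
F8 | step 15 | silyl dienol ketene acetal of 23 (C9=C10 and C8=C15; ketene acetal geometry not defined) | C[C@@]1(CO[Si](C)(C)C(C)(C)C)[C@H]2C[C@@]3(C=CC2=C(OC(C)(C)C)O[Si](C)(C)C)[C@@H](CO[Si](CC)(CC)CC)CC[C@@H]13
F9 | step 15 | 10-epimer of 25 | C[C@@]1(CO[Si](C)(C)C(C)(C)C)[C@H]2C[C@@]3([C@H](O)C=C2C(=O)OC(C)(C)C)[C@@H](CO[Si](CC)(CC)CC)CC[C@@H]13
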